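The route rests on cutting the bond between the side-chain carbonyl carbon and C3 of the furan-2,4-dione (tetronic acid) ring. C3 is the hub of a tricarbonyl array (lactone carbonyl C2, enol carbon C4, exocyclic ketone), so it is brought in as the methylene carbon of an open-chain malonate half-ester of O-benzyl methyl (S)-glycerate. In one flask, magnesium-mediated decarboxylative Claisen acylation with the imidazolide of 13-methyltetradecanoic acid forms the acyl–C3 bond, CO2 leaves as the spent activating group, and fluoride-triggered Dieckmann closure of C3 onto the glycerate ester (C3–C4) builds the ring. The C5 centre comes intact from methyl (S)-glycidate; hydrogenolysis finishes the four-step route.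

Key step: step 3

Remark: the target is handled as the 4-hydroxy tautomer drawn in its SMILES (the enol forms of the tricarbonyl unit interconvert freely), and its C5 centre is (S), which corresponds to the (S)-glycerate series.

Step 1
Reactants: 1 methyl (2S)-oxirane-2-carboxylate; 2 benzyl alcohol
Product: 3 methyl (2S)-3-(benzyloxy)-2-hydroxypropanoate
Conditions: BnOH (3 equiv), BF3·OEt2 (cat.), CH2Cl2, 0 °C to rt
Reagents that add atoms: none
Why: Lewis-acid-catalysed epoxide alcoholysis should proceed by SN2-type attack of benzyl alcohol at the unsubstituted C3, because the ester group disfavours positive charge at C2, and since no bond to C2 is broken its (S) configuration is carried through unchanged.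

Step 2
Reactants: 3 methyl (2S)-3-(benzyloxy)-2-hydroxypropanoate; 4 2,2-dimethyl-1,3-dioxane-4,6-dione (Meldrum's acid)
Product: 5 3-{[(2S)-3-(benzyloxy)-1-methoxy-1-oxopropan-2-yl]oxy}-3-oxopropanoic acid
Conditions: toluene, 90 °C
Reagents that add atoms: none
Why: The secondary hydroxyl should open Meldrum's acid by acyl substitution with loss of acetone (alcoholysis of Meldrum's acid to a malonic acid half-ester) under neutral conditions that leave the methyl ester, the benzyl ether and the stereocentre untouched.

Step 3
Reactants: 5 3-{[(2S)-3-(benzyloxy)-1-methoxy-1-oxopropan-2-yl]oxy}-3-oxopropanoic acid; 6 13-methyltetradecanoic acid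
Product: 9 (5S)-5-[(benzyloxy)methyl]-4-hydroxy-3-(13-methyltetradecanoyl)furan-2(5H)-one, via acyl imidazolide 7 (not isolated), via open-chain beta-keto ester 8 (not isolated)
Conditions: 6, CDI, THF, rt; then 5, MgCl2, Et3N, MeCN/THF, rt to 45 °C; then Bu4NF (excess), THF, rt; aq. HCl work-up
Reagents that add atoms: none
Why: CDI should convert acid 6 into imidazolide 7, which the chelated magnesium enolate of malonate half-ester 5 attacks through carbon to form the bond between the side-chain carbonyl carbon and the future C3, after which loss of CO2 from the acylmalonate gives the magnesium enolate of beta-keto ester 8. Fluoride then removes magnesium as MgF2, and the free tetrabutylammonium enolate attacks the methyl ester carbonyl and expels methoxide, closing the C3–C4 bond of the furanone ring in a 5-exo-trig Dieckmann cyclisation. The closest known reaction types are the Masamune–Brooks decarboxylative Claisen condensation of magnesium malonate half-esters with acyl imidazolides and the fluoride-mediated Dieckmann cyclisation of alpha-(beta-ketoacyloxy) esters to 3-acyltetronic acids. No new stereocentre is formed; the C5 centre comes from 1 and should survive because neither Et3N nor fluoride enolises the alpha-acyloxy ester appreciably and the product is held as its stable tricarbonyl anion. The step needs C- over O-acylation and acylation before ring closure: the first is secured by magnesium chelation of the malonate and by the irreversible decarboxylation, the second by the inertness of the magnesium enolates towards the methyl ester until fluoride is added. The strongly acidic 3-acyltetronate anion is the thermodynamic sink that drives both stages.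

Step 4
Reactants: 9 (5S)-5-[(benzyloxy)methyl]-4-hydroxy-3-(13-methyltetradecanoyl)furan-2(5H)-one
Product: 10 (5S)-4-hydroxy-5-(hydroxymethyl)-3-(13-methyltetradecanoyl)furan-2(5H)-one
Conditions: H2 (1 atm), 10% Pd/C, EtOAc/MeOH, rt
Reagents that add atoms: none
Why: Catalytic hydrogenolysis should cleave the benzylic C–O bond of the ether while the enolised tricarbonyl unit, which is not reduced over Pd/C at 1 atm, and the C5 stereocentre stay intact (benzyl ether hydrogenolysis).

Compound list
1 | methyl (2S)-oxirane-2-carboxylate (methyl (S)-glycidate) | COC(=O)[C@@H]1CO1 | starting material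
2 | benzyl alcohol | OCc1ccccc1 | starting material
3 | methyl (2S)-3-(benzyloxy)-2-hydroxypropanoate | COC(=O)[C@@H](O)COCc1ccccc1 | intermediate
4 | 2,2-dimethyl-1,3-dioxane-4,6-dione (Meldrum's acid) | CC1(C)OC(=O)CC(=O)O1 | starting material
5 | 3-{[(2S)-3-(benzyloxy)-1-methoxy-1-oxopropan-2-yl]oxy}-3-oxopropanoic acid | COC(=O)[C@@H](OC(=O)CC(=O)O)COCc1ccccc1 | intermediate
6 | 13-methyltetradecanoic acid | CC(C)CCCCCCCCCCCC(=O)O | starting material
7 | 1-(13-methyltetradecanoyl)-1H-imidazole | CC(C)CCCCCCCCCCCC(=O)n1ccnc1 | intermediate
8 | methyl (2S)-3-(benzyloxy)-2-[(15-methyl-3-oxohexadecanoyl)oxy]propanoate | CC(C)CCCCCCCCCCCC(=O)CC(=O)O[C@@H](COCc1ccccc1)C(=O)OC | intermediate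
9 | (5S)-5-[(benzyloxy)methyl]-4-hydroxy-3-(13-methyltetradecanoyl)furan-2(5H)-one | CC(C)CCCCCCCCCCCC(=O)C1=C(O)[C@H](COCc2ccccc2)OC1=O | intermediate
10 | (5S)-4-hydroxy-5-(hydroxymethyl)-3-(13-methyltetradecanoyl)furan-2(5H)-one | CC(C)CCCCCCCCCCCC(=O)C1=C(O)[C@H](CO)OC1=O | target
11 | O-benzyl-L-serine (used only in the fallback for step 1) | N[C@@H](COCc1ccccc1)C(=O)O | starting material

Total step count: 4. Longest linear sequence: 4 steps (1 → 3 → 5 → 9 → 10).

Steps most likely to fail

Step 3. The one-flask sequence may lose its order. Decarboxylation may lag behind acylation, fluoride may cleave the alpha-acyloxy ester link instead of triggering ring closure, and a slow closure leaves time for enolisation at the glycerate carbon (erosion of configuration or beta-elimination of benzyloxide). The fallback sets out from compound 3 and comes back to the route at compound 9; it forms the same exocyclic bond on the finished ring. Acetylation of 3 (Ac2O, pyridine, cat. DMAP, CH2Cl2) should give methyl (2S)-2-(acetyloxy)-3-(benzyloxy)propanoate F1. Dieckmann cyclisation of F1 with LiN(SiMe3)2 (THF, −78 °C) should give (5S)-5-[(benzyloxy)methyl]-4-hydroxyfuran-2(5H)-one F2. F2 and acid 6 with DCC and DMAP (CH2Cl2, 0 °C to rt) should undergo 4-O-acylation followed by the DMAP-mediated 1,3-acyl shift from O4 to C3 (Steglich esterification, then a Fries-type rearrangement) to give 9. In either variant the free acid 9 is best isolated by acid–base extraction, since 3-acyltetronic acids bind metal ions on silica.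

Step 1. Regiocontrol in the epoxide opening may be lost, the newly freed hydroxyl may open further epoxide (oligomerisation), or benzyl alcohol may transesterify the methyl ester. The fallback sets out from compound 11, commercial O-benzyl-L-serine, and comes back at compound 3. Diazotisation (NaNO2, aq. H2SO4, 0 °C to rt) should give (2S)-3-(benzyloxy)-2-hydroxypropanoic acid F3 with overall retention, by double inversion through the alpha-lactone. Fischer esterification of F3 (MeOH, cat. H2SO4, rt) should then give 3.

Step 4. The chelating tricarbonyl acid may poison the catalyst, or over-reduction may set in (hydrogenolysis of the allylic C5–O1 bond, reduction of the side-chain ketone). The fallback sets out from compound 9 and arrives at compound 10 without any new compound. Lewis-acid dealkylation with BCl3 and pentamethylbenzene as cation scavenger (CH2Cl2, −78 °C, then MeOH/aqueous work-up) removes the benzyl group without hydrogen or a metal surface.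

Further compounds
F1 | step 3 | methyl (2S)-2-(acetyloxy)-3-(benzyloxy)propanoate | COC(=O)[C@@H](OC(C)=O)COCc1ccccc1
F2 | step 3 | (5S)-5-[(benzyloxy)methyl]-4-hydroxyfuran-2(5H)-one | O=C1C=C(O)[C@H](COCc2ccccc2)O1
F3 | step 1 | (2S)-3-(benzyloxy)-2-hydroxypropanoic acid | O[C@@H](COCc1ccccc1)C(=O)O
F0 | step 4 | none | none
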